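The earlier runs and the new flask stem from a simulated flask with made-up constants; scatter was added.

In a one-step world starting material has a single exit and no question of share arises. The zero of my scale was therefore the next simplest world: two first-order exits from one species, where the ratio of rates holds at any concentration and feeding shifts nothing.

| flask | starting material | reagent | remark | time |
|---|---|---|---|---|
| north | 0.0010 M | 0.95 mM | run made earlier |  |
| west | 0.0014 M | 0.95 mM | run made earlier |  |
| south | 0.0022 M | 0.95 mM | run made earlier |  |
| east | 0.0010 M | 1.4 mM | run made earlier |  |
| Tuesday's | 0.0010 M (fed, over 25 s) | 0.950 mM | all else is in the flask from the start; the feed brings no volume worth counting | 2.0 min |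
| Friday's | 0.0010 M | 0.950 mM | everything together at the start | 2.0 min |
| Monday's | 0.0010 M | 0.950 mM (fed, over 25 s) | all else is in the flask from the start; the feed brings no volume worth counting | 2.0 min |

- north (time / s: target / %, side product A / %, starting material / %): 20.0: 0, 43, 44; 40.0: 6, 60, 21; 60.0: 12, 66, 10; 80.0: 14, 74, 5; 90.0: 15, 74, 2; 120: 19, 76, 0
- west (time / s: target / %, side product A / %, starting material / %): 10.0: 0, 24, 67; 15.0: 1, 31, 54; 25.0: 3, 47, 38; 40.0: 4, 62, 19; 80.0: 12, 73, 5
- south (time / s: target / %, side product A / %, starting material / %): 10.0: 1, 26, 64; 15.0: 2, 33, 55; 25.0: 2, 45, 37; 40.0: 6, 60, 19; 60.0: 6, 68, 11; 80.0: 13, 73, 5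
- east (time / s: target / %, side product A / %, starting material / %): 15.0: 0, 34, 59; 30.0: 6, 53, 32; 40.0: 6, 61, 21; 60.0: 15, 71, 8; 80.0: 15, 74, 4

(standard deviation of a reading: 1.5 percentage points)



1. the flask that comes out highest in share of target in target plus side product A, or "all alike" when all lie within 1.5 percentage points (Tuesday's / Friday's / Monday's / all alike)
2. share of target in target plus side product A at the end, Tuesday's
3. share of target in target plus side product A at the end, Friday's
4. share of target in target plus side product A at the end, Monday's

I read the ladder from its fastest rung. Starting material stood between 19% and 21% at 40.0 s in the four runs, so its loss looked first order and free of reagent, and the north run gave a half-life of 18.1 s. Next came the feed of 25 s, longer than that half-life, and material fed over it entered on average 12.5 s late. Slower again was a gap in the north run's balance: 12.0% at 60.0 s and 5.00% at 120 s, a rough half-life of 47.5 s, slower than the first rung.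

The first rung gave the split. With starting material at 0%, the north run held 76% side product A, so I took 24.0% as the branching fraction s, the share of spent starting material that does not become side product A. In the south run side product A reached 1.61 mM, more than the 0.95 mM of reagent charged, so that exit did not use reagent one for one, and as an estimate I reckoned Monday's flask with Friday's. Friday's repeats the north recipe, whose share read 20.0%. For Tuesday's flask I reckoned that the delay leaves a gap of 6.00%, which puts its target 1 percentage point lower, less than the margin.

The forecast gave 19.5%, 20.3% and 20% for Tuesday's, Friday's and Monday's, all alike, saying “feeding cannot change selectivity”.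

The flasks gave 17.3%, 18.2% and 18.1%: all alike.

    reagent + intermediate → target (k = 34.0 /M/s)
    reagent ⇌ dormant form (K = 0.690, k = 0.150 /s)
    starting material → side product A (k = 0.0300 /s)
    starting material ⇌ intermediate (K = 13.0, k = 0.00900 /s)
    starting material + target → side product B (k = 5.40 /M/s)

In Tuesday's flask the two exits of starting material ran side by side, the midpoints of their turnover falling at 0.515 min for side product A and 0.506 min for intermediate. Intermediate went on with reagent to target, 5.75% still standing at 2.00 min against 4.78% in Friday's, and at 20.0 min Tuesday's share was 22.0% against my s of 24.0%. Tuesday's read at 50 s had 24.1% starting material left, so s puts 57.7% in side product A and 18.2% beyond it. It held 58.4% side product A, 11.4% intermediate and 5.70% target, a share of 8.89%.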